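**Plan** (decalin numbering: C-1 quaternary carbon, C-2 dienyl-bearing CH, C-3=C-4, C-4a and C-8a ring fusion, C-6 methyl-bearing CH; ring A = C-4a/5/6/7/8/8a, ring B = C-1/2/3/4/4a/8a)
1. Cuts: the tetramic acid at C-3'–C-4' (Lacey–Dieckmann) and at the amide bond, giving L-threonine and a decalin β-keto thioester, hence a decalin-1-carbaldehyde; the C-2 dienyl chain back to a CH2OTBS group.
2. Ring B is then cut at C-1–C-8a. The enabling feature is that quaternary C-1 carries an exocyclic carbonyl carbon and is bonded to ring-fusion carbon C-8a, the product pattern of an epoxide-to-aldehyde 1,2-shift. Putting the formyl carbon back into the ring between C-8a and C-1 gives a trans-fused cyclohepta-1,4-diene epoxide (ring B plus one atom).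
3. Forward: (S)-5-methylcyclohexenone (ring A) + (Z)-alkenylcopper + allyl iodide, deoxygenation, allyl-to-propenyl isomerisation, RCM to the seven-membered ring, epoxidation, ring contraction to the decalin aldehyde, then thioester aldol/oxidation, Takai/Stille diene, aminolysis with the threonine ester, Dieckmann.
4. Stereochemistry: C-6 is bought; C-4a and C-8a are relayed from it (cuprate anti to methyl, allylation anti to the new group); C-2 comes from a copper-catalysed enantioselective allylic substitution; quaternary C-1 is relayed from C-2 (epoxidation anti to CH2OTBS, then stereospecific shift); C-5' and the carbinol come from L-threonine; diene geometry from Takai olefination and Stille coupling.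

Key step: step 12

Assumption: (S)-5-methylcyclohex-2-en-1-one and (E)-tributyl(prop-1-enyl)stannane are bought as single isomers (the enone is otherwise three known steps from commercial (S)-pulegone).

Step 1
Reactants: 1 (tert-butyldimethylsilyloxy)acetaldehyde; 2 ethyl 2-(triphenylphosphoranylidene)propanoate
Product: 3 ethyl (E)-4-(TBS-oxy)-2-methylbut-2-enoate
Conditions: CH2Cl2, 0 °C → rt
Reagents that add atoms: ethyl 2-(triphenylphosphoranylidene)propanoate, CCOC(=O)C(C)=P(c1ccccc1)(c1ccccc1)c1ccccc1
Why: Wittig olefination with a stabilised ylide should give the (E)-trisubstituted enoate.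

Step 2
Reactants: 3 ethyl (E)-4-(TBS-oxy)-2-methylbut-2-enoate
Product: 4 (E)-4-(TBS-oxy)-2-methylbut-2-en-1-ol
Conditions: DIBAL-H (2.2 equiv), CH2Cl2, −78 °C; Rochelle salt work-up
Reagents that add atoms: none
Why: DIBAL-H reduces the enoate in 1,2-fashion to the allylic alcohol without touching the alkene geometry or the silyl ether (ester reduction).

Step 3
Reactants: 4 (E)-4-(TBS-oxy)-2-methylbut-2-en-1-ol; 5 diethyl chlorophosphate
Product: 6 (E)-allylic diethyl phosphate
Conditions: Et3N, DMAP (cat.), CH2Cl2, 0 °C
Reagents that add atoms: diethyl chlorophosphate, CCOP(=O)(Cl)OCC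
Why: Phosphorylation of the primary allylic alcohol installs the leaving group needed for copper-catalysed allylic substitution.

Step 4
Reactants: 6 (E)-allylic diethyl phosphate; 7 ethynyltrimethylsilane
Product: 9 (S)-silylated 1,4-enyne, via alkynylaluminium reagent 8 (not isolated)
Conditions: 7, DIBAL-H, Et3N (5 mol %), hexanes, 55 °C; then 6, CuCl2·2H2O (5 mol %), chiral sulfonate-bearing imidazolinium salt (N-heterocyclic carbene precursor, 5.5 mol %), THF, −30 °C → rt
Reagents that add atoms: ethynyltrimethylsilane, C#C[Si](C)(C)C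
Why: Copper-catalysed enantioselective SN2' allylic substitution with the alkynylaluminium reagent attacks the γ-carbon bearing CH2OTBS, creating the tertiary propargylic stereocentre (future C-2) and the 1,1-disubstituted alkene; the face is fixed by the E alkene and the antipode of the carbene ligand chosen to give the S product.

Step 5
Reactants: 9 (S)-silylated 1,4-enyne; 10 N-iodosuccinimide
Product: 11 (S)-iodoalkyne
Conditions: NIS, AgNO3 (10 mol %), acetone, rt, dark
Reagents that add atoms: N-iodosuccinimide, O=C1CCC(=O)N1I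
Why: Silver-catalysed iododesilylation replaces the alkynyl C–Si bond by C–I and leaves the silyl ether and the alkene untouched.

Step 6
Reactants: 11 (S)-iodoalkyne
Product: 12 (R,Z)-iodoalkene
Conditions: 2-nitrobenzenesulfonylhydrazide, Et3N, THF/i-PrOH, rt
Reagents that add atoms: none
Why: Diimide generated in situ adds H2 syn to the iodoalkyne, which is reduced much faster than the 1,1-disubstituted alkene, so the (Z)-iodoalkene should result without loss of iodine (diimide reduction).

Step 7
Reactants: 12 (R,Z)-iodoalkene; 13 (S)-5-methylcyclohex-2-en-1-one; 14 allyl iodide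
Product: 17 (2R,3R,5S)-2-allyl-3-alkenyl-5-methylcyclohexanone, via alkenyllithium 15 (not isolated), via lithium enolate 16 (not isolated)
Conditions: 12, t-BuLi (2.0 equiv), Et2O, −78 °C; CuI·PBu3, −78 °C; 13, −78 → −40 °C; then HMPA, allyl iodide, −40 → −10 °C
Reagents that add atoms: (S)-5-methylcyclohex-2-en-1-one, O=C1C=CC[C@H](C)C1; allyl iodide, C=CCI
Why: Conjugate addition of the alkenylcopper occurs anti to the C-5 methyl group (axial attack on the half-chair with equatorial methyl) and the enolate is allylated anti to the new β-substituent, so the 2,3-trans-3,5-trans ketone should result (three-component coupling).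

Step 8
Reactants: 17 (2R,3R,5S)-2-allyl-3-alkenyl-5-methylcyclohexanone; 18 4-methylbenzenesulfonohydrazide
Product: 20 deoxygenated allyl triene, via tosylhydrazone 19 (not isolated)
Conditions: TsNHNH2, EtOH, rt; then catecholborane, CHCl3, 0 °C; NaOAc·3H2O, reflux
Reagents that add atoms: none
Why: Reduction of the tosylhydrazone with catecholborane and loss of sulfinate and N2 removes the carbonyl oxygen under non-basic conditions, so the α-stereocentre set in step 7 is not equilibrated (tosylhydrazone deoxygenation).

Step 9
Reactants: 20 deoxygenated allyl triene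
Product: 21 (E)-propenyl triene
Conditions: [Ir(cod)(PMePh2)2]PF6 (2 mol %, activated with H2, then degassed), THF, rt
Reagents that add atoms: none
Why: The cationic iridium hydride catalyst isomerises only the monosubstituted terminal alkene to the (E)-propenyl group, leaving the 1,1-disubstituted and cis-disubstituted alkenes in place (alkene isomerisation).

Step 10
Reactants: 21 (E)-propenyl triene
Product: 22 trans-fused bicyclic cyclohepta-1,4-diene
Conditions: second-generation Hoveyda–Grubbs catalyst [RuCl2(H2IMes)(=CH-C6H4-2-OiPr)] (10 mol %), 1,4-benzoquinone (20 mol %), toluene (0.002 M), 80 °C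
Reagents that add atoms: none
Why: Ring-closing metathesis between the propenyl and isopropenyl groups, the only pair that can give an unstrained ring, should close the seven-membered ring as the trisubstituted cis-alkene with loss of propene; no stereocentre is touched.

Step 11
Reactants: 22 trans-fused bicyclic cyclohepta-1,4-diene; 23 3-chloroperbenzoic acid
Product: 24 trisubstituted epoxide
Conditions: mCPBA (1.0 equiv), NaHCO3, CH2Cl2, −20 °C
Reagents that add atoms: 3-chloroperbenzoic acid, OOC(=O)c1cccc(Cl)c1
Why: The peracid epoxidises the more electron-rich trisubstituted alkene in preference to the cis-disubstituted one and approaches the face opposite the pseudoaxial CH2OTBS group on the adjacent allylic carbon, which is also the face of the neighbouring ring-fusion hydrogen (Prilezhaev epoxidation).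

Step 12
Reactants: 24 trisubstituted epoxide
Product: 25 decalin-1-carbaldehyde
Conditions: MABR [methylaluminium bis(4-bromo-2,6-di-tert-butylphenoxide), MeAl(OC6H2-4-Br-2,6-tBu2)2, 2 equiv], CH2Cl2, −78 °C; aqueous work-up
Reagents that add atoms: none
Why: MABR coordinates the epoxide oxygen and ionises the tertiary C–O bond at the methyl-bearing carbon, and the ring bond from the epoxide CH to ring-fusion carbon C-8a, held anti to the departing oxygen, shifts to that carbon while the epoxide CH collapses to the formyl group (Meinwald-type semipinacol rearrangement). The closest known reaction type is the MABR-promoted rearrangement of trisubstituted epoxides to α-quaternary aldehydes by alkyl shift, including the contraction of 1-methylcycloalkene oxides to 1-methylcycloalkanecarbaldehydes. Ring B (the cyclohexene C-1/C-2/C-3/C-4/C-4a/C-8a) is closed by this 1,2-alkyl shift, that is, by contraction of the seven-membered ring to the six-membered one with extrusion of the carbinol carbon as the exocyclic CHO. The quaternary centre C-1 is set by the epoxide configuration, because C-8a enters with inversion opposite the C–O bond and the formyl group therefore ends on the face the oxygen occupied (trans to the C-2 CH2OTBS group, cis to H-8a), while C-8a migrates with retention and C-2, C-4a and C-6 are untouched. The step needs ring-bond migration to win over hydride shift from the epoxide CH (which would give the cycloheptenone) and over hydride shift from the allylic C-2–H; the bulky, oxygenophilic aluminium phenoxide at −78 °C is chosen because it favours alkyl over hydride shift, and the flexible cycloheptene can place the migrating C–C bond antiperiplanar to the breaking C–O bond.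

Step 13
Reactants: 25 decalin-1-carbaldehyde; 26 S-tert-butyl ethanethioate
Product: 28 β-hydroxy thioester, via lithium thioester enolate 27 (not isolated)
Conditions: 26, LDA, THF, −78 °C; then 25, −78 °C; NH4Cl quench
Reagents that add atoms: S-tert-butyl ethanethioate, CC(=O)SC(C)(C)C
Why: Aldol addition of the lithium thioester enolate to the non-enolisable neopentyl aldehyde gives the β-hydroxy thioester, whose new carbinol centre is inconsequential because it is oxidised in step 15.

Step 14
Reactants: 28 β-hydroxy thioester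
Product: 29 diol thioester
Conditions: HF·pyridine, pyridine, THF, 0 °C → rt
Reagents that add atoms: none
Why: Buffered HF·pyridine cleaves the primary silyl ether without retro-aldol or thioester cleavage (desilylation).

Step 15
Reactants: 29 diol thioester
Product: 30 keto aldehyde thioester
Conditions: Dess–Martin periodinane (3 equiv), NaHCO3, CH2Cl2, 0 °C → rt
Reagents that add atoms: none
Why: Dess–Martin oxidation converts the secondary alcohol into the β-keto thioester and the primary alcohol into the aldehyde in one operation under buffered, non-basic conditions that should not epimerise C-2.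

Step 16
Reactants: 30 keto aldehyde thioester; 31 iodoform
Product: 32 (E)-iodoalkene β-keto thioester
Conditions: CrCl2 (6 equiv), CHI3 (2 equiv), THF/dioxane, 0 °C → rt
Reagents that add atoms: iodoform, IC(I)I
Why: Takai olefination converts only the aldehyde into the (E)-iodoalkene; the geminal dichromium reagent is non-basic, so the α-stereocentre at C-2 and the acidic β-keto thioester are not disturbed.

Step 17
Reactants: 32 (E)-iodoalkene β-keto thioester; 33 (E)-tributyl(prop-1-en-1-yl)stannane
Product: 34 (1E,3E)-dienyl β-keto thioester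
Conditions: Pd2(dba)3 (5 mol %), AsPh3 (20 mol %), NMP, rt → 40 °C
Reagents that add atoms: (E)-tributyl(prop-1-en-1-yl)stannane, C/C=C/[Sn](CCCC)(CCCC)CCCC
Why: Stille coupling joins the alkenyl iodide and the (E)-propenylstannane with retention of both alkene geometries under neutral conditions, giving the (1E,3E)-diene.

Step 18
Reactants: 35 methyl L-threoninate hydrochloride; 36 tert-butyldimethylsilyl chloride
Product: 37 methyl O-TBS-L-threoninate
Conditions: TBSCl, imidazole, DMF, rt; aqueous work-up
Reagents that add atoms: tert-butyldimethylsilyl chloride, CC(C)(C)[Si](C)(C)Cl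
Why: Silylation of the secondary hydroxyl of L-threonine methyl ester (any N-silyl group is lost on aqueous work-up) protects it against retro-aldol and acylation in the following steps.

Step 19
Reactants: 34 (1E,3E)-dienyl β-keto thioester; 37 methyl O-TBS-L-threoninate
Product: 38 β-keto amide
Conditions: AgOCOCF3 (1.5 equiv), Et3N, THF, 0 °C → rt
Reagents that add atoms: methyl O-(tert-butyldimethylsilyl)-L-threoninate, COC(=O)[C@H]([C@@H](C)O[Si](C)(C)C(C)(C)C)N
Why: The thiophilic silver salt activates the tert-butyl thioester towards aminolysis by the threonine amine, giving the β-keto amide without touching either stereocentre of the amino ester (silver-mediated thioester aminolysis).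

Step 20
Reactants: 38 β-keto amide
Product: 39 O-TBS tetramic acid
Conditions: NaOMe (3 equiv), MeOH, rt; then dilute HCl to pH 3
Reagents that add atoms: none
Why: Lacey–Dieckmann cyclisation of the β-keto amide enolate onto the methyl ester closes the pyrrolidine-2,4-dione, C-5' being retained under short exposure to methoxide at room temperature.

Step 21
Reactants: 39 O-TBS tetramic acid
Product: 40 target
Conditions: aqueous HF (48 %), MeCN, 0 °C → rt
Reagents that add atoms: none
Why: Aqueous HF in acetonitrile removes the secondary silyl ether without affecting the acyl tetramic acid or the diene (desilylation).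

**Compound list**
1 | (tert-butyldimethylsilyloxy)acetaldehyde | O=CCO[Si](C)(C)C(C)(C)C | starting material
2 | ethyl 2-(triphenylphosphoranylidene)propanoate | CCOC(=O)C(C)=P(c1ccccc1)(c1ccccc1)c1ccccc1 | starting material
3 | ethyl (2E)-4-[(tert-butyldimethylsilyl)oxy]-2-methylbut-2-enoate | CCOC(=O)/C(C)=C/CO[Si](C)(C)C(C)(C)C | intermediate
4 | (2E)-4-[(tert-butyldimethylsilyl)oxy]-2-methylbut-2-en-1-ol | OC/C(C)=C/CO[Si](C)(C)C(C)(C)C | intermediate
5 | diethyl chlorophosphate | CCOP(=O)(Cl)OCC | starting material
6 | (2E)-4-[(tert-butyldimethylsilyl)oxy]-2-methylbut-2-en-1-yl diethyl phosphate | CCOP(=O)(OCC)OC/C(C)=C/CO[Si](C)(C)C(C)(C)C | intermediate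
7 | ethynyltrimethylsilane | C#C[Si](C)(C)C | starting material
8 | diisobutyl[(trimethylsilyl)ethynyl]aluminium | CC(C)C[Al](CC(C)C)C#C[Si](C)(C)C | intermediate (not isolated)
9 | (S)-tert-butyldimethyl({3-methyl-2-[(trimethylsilyl)ethynyl]but-3-en-1-yl}oxy)silane | CC(C)(C)[Si](C)(C)OC[C@@H](C(C)=C)C#C[Si](C)(C)C | intermediate
10 | N-iodosuccinimide | O=C1CCC(=O)N1I | starting material
11 | (S)-tert-butyl{[2-(iodoethynyl)-3-methylbut-3-en-1-yl]oxy}dimethylsilane | CC(C)(C)[Si](C)(C)OC[C@@H](C(C)=C)C#CI | intermediate
12 | (R)-tert-butyl({2-[(Z)-2-iodoethenyl]-3-methylbut-3-en-1-yl}oxy)dimethylsilane | CC(C)(C)[Si](C)(C)OC[C@@H](C(C)=C)/C=C\I | intermediate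
13 | (S)-5-methylcyclohex-2-en-1-one | O=C1C=CC[C@H](C)C1 | starting material
14 | allyl iodide | C=CCI | starting material
15 | (Z)-alkenyllithium from 12 (same R centre) | CC(C)(C)[Si](C)(C)OC[C@@H](C(C)=C)/C=C\[Li] | intermediate (not isolated)
16 | lithium enolate of the conjugate adduct (alkenyl group trans to methyl) | CC(C)(C)[Si](C)(C)OC[C@@H](C(C)=C)/C=C\[C@H]1C[C@H](C)CC(O[Li])=C1 | intermediate (not isolated)
17 | (2R,3R,5S)-2-allyl-3-[(1Z,3R)-3-{[(tert-butyldimethylsilyl)oxy]methyl}-4-methylpenta-1,4-dien-1-yl]-5-methylcyclohexan-1-one | CC(C)(C)[Si](C)(C)OC[C@@H](C(C)=C)/C=C\[C@H]1C[C@H](C)CC(=O)[C@@H]1CC=C | intermediate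
18 | 4-methylbenzenesulfonohydrazide | Cc1ccc(cc1)S(=O)(=O)NN | starting material
19 | tosylhydrazone of 17 | CC(C)(C)[Si](C)(C)OC[C@@H](C(C)=C)/C=C\[C@H]1C[C@H](C)CC(=NNS(=O)(=O)c2ccc(C)cc2)[C@@H]1CC=C | intermediate (not isolated)
20 | 1-allyl-2-[(1Z,3R)-3-(TBS-oxymethyl)-4-methylpenta-1,4-dienyl]-4-methylcyclohexane (deoxo-17; allyl and alkenyl trans, alkenyl and methyl trans) | CC(C)(C)[Si](C)(C)OC[C@@H](C(C)=C)/C=C\[C@H]1C[C@H](C)CC[C@@H]1CC=C | intermediate
21 | (E)-prop-1-enyl isomer of 20 (ring configuration unchanged) | CC(C)(C)[Si](C)(C)OC[C@@H](C(C)=C)/C=C\[C@H]1C[C@H](C)CC[C@@H]1/C=C/C | intermediate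
22 | tert-butyl{[3,9-dimethylbicyclo[5.4.0]undeca-2,5-dien-4-yl]methoxy}dimethylsilane, trans-fused (H-1 and H-4 cis, H-7 trans to H-1, 9-methyl cis to H-7) | CC(C)(C)[Si](C)(C)OC[C@@H]1C=C[C@H]2C[C@H](C)CC[C@@H]2C=C1C | intermediate
23 | 3-chloroperbenzoic acid | OOC(=O)c1cccc(Cl)c1 | starting material
24 | 2,3-epoxide of 22, oxygen on the face of H-1 and H-4 (anti to CH2OTBS) | CC(C)(C)[Si](C)(C)OC[C@@H]1C=C[C@H]2C[C@H](C)CC[C@@H]2[C@H]3O[C@@]13C | intermediate
25 | (1R,2R,4aR,6R,8aS)-2-{[(tert-butyldimethylsilyl)oxy]methyl}-1,6-dimethyl-1,2,4a,5,6,7,8,8a-octahydronaphthalene-1-carbaldehyde | CC(C)(C)[Si](C)(C)OC[C@@H]1C=C[C@H]2C[C@H](C)CC[C@@H]2[C@@]1(C)C=O | intermediate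
26 | S-tert-butyl ethanethioate | CC(=O)SC(C)(C)C | starting material
27 | lithium enolate of 26 | [Li]OC(=C)SC(C)(C)C | intermediate (not isolated)
28 | S-tert-butyl 3-[(1R,2R,4aR,6R,8aS)-2-{[(tert-butyldimethylsilyl)oxy]methyl}-1,6-dimethyl-1,2,4a,5,6,7,8,8a-octahydronaphthalen-1-yl]-3-hydroxypropanethioate (carbinol epimers) | CC(C)(C)[Si](C)(C)OC[C@@H]1C=C[C@H]2C[C@H](C)CC[C@@H]2[C@@]1(C)C(O)CC(=O)SC(C)(C)C | intermediate
29 | S-tert-butyl 3-hydroxy-3-[(1R,2R,4aR,6R,8aS)-2-(hydroxymethyl)-1,6-dimethyl-1,2,4a,5,6,7,8,8a-octahydronaphthalen-1-yl]propanethioate (carbinol epimers) | OC[C@@H]1C=C[C@H]2C[C@H](C)CC[C@@H]2[C@@]1(C)C(O)CC(=O)SC(C)(C)C | intermediate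
30 | S-tert-butyl 3-[(1R,2R,4aR,6R,8aS)-2-formyl-1,6-dimethyl-1,2,4a,5,6,7,8,8a-octahydronaphthalen-1-yl]-3-oxopropanethioate | O=C[C@@H]1C=C[C@H]2C[C@H](C)CC[C@@H]2[C@@]1(C)C(=O)CC(=O)SC(C)(C)C | intermediate
31 | iodoform | IC(I)I | starting material
32 | S-tert-butyl 3-[(1R,2S,4aR,6R,8aS)-2-[(E)-2-iodoethenyl]-1,6-dimethyl-1,2,4a,5,6,7,8,8a-octahydronaphthalen-1-yl]-3-oxopropanethioate | I/C=C/[C@@H]1C=C[C@H]2C[C@H](C)CC[C@@H]2[C@@]1(C)C(=O)CC(=O)SC(C)(C)C | intermediate
33 | (E)-tributyl(prop-1-en-1-yl)stannane | C/C=C/[Sn](CCCC)(CCCC)CCCC | starting material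
34 | S-tert-butyl 3-[(1R,2R,4aR,6R,8aS)-1,6-dimethyl-2-[(1E,3E)-penta-1,3-dien-1-yl]-1,2,4a,5,6,7,8,8a-octahydronaphthalen-1-yl]-3-oxopropanethioate | C/C=C/C=C/[C@@H]1C=C[C@H]2C[C@H](C)CC[C@@H]2[C@@]1(C)C(=O)CC(=O)SC(C)(C)C | intermediate
35 | methyl L-threoninate hydrochloride | COC(=O)[C@H]([C@@H](C)O)N.Cl | starting material
36 | tert-butyldimethylsilyl chloride | CC(C)(C)[Si](C)(C)Cl | starting material
37 | methyl (2S,3R)-2-amino-3-[(tert-butyldimethylsilyl)oxy]butanoate | COC(=O)[C@H]([C@@H](C)O[Si](C)(C)C(C)(C)C)N | intermediate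
38 | methyl (2S,3R)-3-[(tert-butyldimethylsilyl)oxy]-2-{3-[(1R,2R,4aR,6R,8aS)-1,6-dimethyl-2-[(1E,3E)-penta-1,3-dien-1-yl]-1,2,4a,5,6,7,8,8a-octahydronaphthalen-1-yl]-3-oxopropanamido}butanoate | C/C=C/C=C/[C@@H]1C=C[C@H]2C[C@H](C)CC[C@@H]2[C@@]1(C)C(=O)CC(=O)N[C@@H]([C@@H](C)O[Si](C)(C)C(C)(C)C)C(=O)OC | intermediate
39 | (5S)-5-{(1R)-1-[(tert-butyldimethylsilyl)oxy]ethyl}-3-{[(1R,2R,4aR,6R,8aS)-1,6-dimethyl-2-[(1E,3E)-penta-1,3-dien-1-yl]-1,2,4a,5,6,7,8,8a-octahydronaphthalen-1-yl]carbonyl}-4-hydroxy-1,5-dihydro-2H-pyrrol-2-one | C/C=C/C=C/[C@@H]1C=C[C@H]2C[C@H](C)CC[C@@H]2[C@@]1(C)C(=O)C1=C(O)[C@H]([C@@H](C)O[Si](C)(C)C(C)(C)C)NC1=O | intermediate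
40 | (5S)-3-{[(1R,2R,4aR,6R,8aS)-1,6-dimethyl-2-[(1E,3E)-penta-1,3-dien-1-yl]-1,2,4a,5,6,7,8,8a-octahydronaphthalen-1-yl]carbonyl}-4-hydroxy-5-[(1R)-1-hydroxyethyl]-1,5-dihydro-2H-pyrrol-2-one | C/C=C/C=C/[C@@H]1C=C[C@H]2C[C@H](C)CC[C@@H]2[C@@]1(C)C(=O)C1=C(O)[C@H]([C@@H](C)O)NC1=O | target

**Count.** Total: 21 steps. Longest linear sequence: 20 steps (steps 1–17 and 19–21).

**Steps most likely to fail**

Step 12. Hydride shift from the epoxide CH, or ionisation followed by hydride shift or elimination at the allylic C-2 position, may outrun migration of the ring bond, giving cycloheptenone or diene products instead of ring contraction. The fallback sets out from 22 and returns at 25, replacing the concerted Lewis-acid shift by a stepwise halohydrin-salt semipinacol. N-Bromosuccinimide in wet DMSO should give bromohydrin F1 (bromonium on the face anti to CH2OTBS, water at the tertiary carbon). K2CO3 in MeOH closes it to the diastereomeric epoxide F2 (oxygen syn to CH2OTBS). LiBr with HMPA in toluene at 80 °C should open F2 at the tertiary carbon with inversion to the bromo alkoxide F3 (not isolated), in which C-8a shifts anti to bromide and expels it. The two inversions at C-1 place the formyl group on the same face as in the direct route, so 25 results.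

Step 4. Enantiofacial discrimination by the copper catalyst may be insufficient on this 2-methyl-substituted allylic phosphate (and SN2' versus SN2 selectivity may erode). The fallback sets out from 6 and returns at 17, replacing asymmetric catalysis by diastereomer separation. Reagent 8 and 6 are combined with an achiral catalyst (CuCl2·2H2O with 1,3-dimesitylimidazolinium chloride) to give racemic enyne F4. The operations of steps 5 and 6 convert it into racemic iodoalkyne F5 and racemic (Z)-iodoalkene F6. Coupling of F6 with single-enantiomer 13 as in step 7 gives 17 together with its side-chain epimer F7; these are diastereomers and are separated by chromatography.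

Step 7. Allylation of the copper/lithium enolate may be slow, so that proton transfer and enolate equilibration lead to regioisomeric or poly-allylated ketones. The fallback sets out from 12 and 13 and returns at 17. The enolate 16, generated as in step 7, is trapped on oxygen with allyl chloroformate to give allyl enol carbonate F8. Pd(PPh3)4 (zerovalent palladium) in THF then effects decarboxylative Tsuji allylation, delivering the allyl group regiospecifically to the α-carbon and anti to the neighbouring alkenyl group.

**Further compounds**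
F1 | step 12 | bromohydrin of 22 (Br on the CH next to the ring fusion, anti to CH2OTBS; tertiary OH on the opposite face) | CC(C)(C)[Si](C)(C)OC[C@@H]1C=C[C@H]2C[C@H](C)CC[C@@H]2[C@@H](Br)[C@]1(C)O
F2 | step 12 | epoxide diastereomer of 24 (oxygen syn to CH2OTBS) | CC(C)(C)[Si](C)(C)OC[C@@H]1C=C[C@H]2C[C@H](C)CC[C@@H]2[C@@H]3O[C@]13C
F3 | step 12 | lithium alkoxide of the tertiary bromide (not isolated) | CC(C)(C)[Si](C)(C)OC[C@@H]1C=C[C@H]2C[C@H](C)CC[C@@H]2[C@H](O[Li])[C@@]1(C)Br
F4 | step 4 | racemic form of enyne 9 | CC(C)(C)[Si](C)(C)OCC(C(C)=C)C#C[Si](C)(C)C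
F5 | step 4 | racemic form of iodoalkyne 11 | CC(C)(C)[Si](C)(C)OCC(C(C)=C)C#CI
F6 | step 4 | racemic form of (Z)-iodoalkene 12 | CC(C)(C)[Si](C)(C)OCC(C(C)=C)/C=C\I
F7 | step 4 | side-chain epimer of ketone 17 | CC(C)(C)[Si](C)(C)OC[C@H](C(C)=C)/C=C\[C@H]1C[C@H](C)CC(=O)[C@@H]1CC=C
F8 | step 7 | allyl enol carbonate of the conjugate adduct | CC(C)(C)[Si](C)(C)OC[C@@H](C(C)=C)/C=C\[C@H]1C[C@H](C)CC(OC(=O)OCC=C)=C1
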